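## Structural features

The target is a heterodimer. A 2,3-dihydro-1-benzofuran whose benzene ring (ring A) is a fully substituted acylphloroglucinol (C4–OH, C5–acetyl, C6–OH, O1 on C7a) is joined through one methylene at C7 to C3 of a 6-ethyl-4-hydroxy-5-methyl-2H-pyran-2-one (ring C). The dihydrofuran (ring B) carries a 6-methylhepta-1,5-dien-2-yl chain at C2, so C2 is both an ether carbon and an allylic carbon, and its neighbour C3 is an unsubstituted benzylic CH2. C2 is the only stereocentre (R) and has no stereogenic neighbour, so it must be set by a reagent or catalyst. The fragile groups are the 1,1-disubstituted and trisubstituted alkenes (protic acid, electrophiles, hydrogenation), the allylic aryl ether bond O1–C2 (ionisation by strong Lewis acid or zerovalent palladium would erase the configuration), the two chelated acidic phenols, the enolic 4-hydroxypyranone, and the methylene bridge between two vinylogous acids. The real difficulty is twofold: every oxygen on the hexasubstituted ring A must be told apart, and an isolated stereocentre must be created on ring B in the presence of two alkenes. The key step uses the fact that C3 is a plain CH2 and C2 an O–CH next to an alkene: C2–C3 can be formed by insertion of a carbene at C3 into one O–CH2 hydrogen of a 2-substituted allyl ether on O1, which closes ring B and sets C2 together.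

## Logic of the disconnections

**20 ⇒ 13 + 18.** The bond between C7 and the bridge methylene is cut. C7 is the only unsubstituted position of ring A in 13 and is activated by O1 and the 6-hydroxyl, and 18 releases the bridge carbon as the exocyclic methylene of 19 on loss of its amine. This separates the chiral half from an achiral pyranone and makes the last step convergent. The forward step must give C-alkylation at C7, avoid self-coupling of pyranone units, and run under near-neutral conditions that spare the diene and the O1–C2 bond.

**18 ⇒ 17 ⇒ 15 + 16 ⇒ 14.** The C3–CH2N bond of 18 is cut (Mannich), then pyranone bonds C4–C5 and O1–C2 of 17. The five carbons of 14 supply C5, C6 and their alkyl groups, and 16 supplies C2–C4. The symmetry of 14 removes any regiochemical question in forming 15. The annulation must C-acylate first and O-acylate second.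

**13 ⇒ 12.** Two O–Si bonds are cut. The phenols must be masked during the carbene step because acidic hydroxyls would protonate 11. Silyl ethers are chosen because they have no C–H bond next to oxygen to compete for the carbene and they come off with buffered fluoride, which leaves the alkenes and C2 alone.

**12 ⇒ 10 (through 11).** The C2–C3 bond is cut. This opens ring B and removes the only stereocentre, leaving an achiral aryl ether with a carbene precursor at the future C3. The forward step must select one of two enantiotopic hydrogens and prefer 1,5-insertion over every other reaction of the carbene and of 11.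

**10 ⇒ 9 ⇒ 8.** The C=N bond is cut, then the two O–Si bonds. The aldehyde of 9 lies between an ether and a silyl ether, and the ketone lies between two silyl ethers, so condensation should occur at the aldehyde alone. The silyl ether beside the aldehyde is an activated one, so the condensation must be non-hydrolytic and brief.

**8 ⇒ 6 (through 7).** The ring–CHO bond is cut. In 6 a mirror plane passes through the acetyl-bearing carbon and the ether-bearing carbon, so the two free ring positions are equivalent and formylation can give only one product. Placing this cut after the ether cut avoids having to choose among three hydroxyls of a formylated triol. The formylation must spare the two alkenes and the acetyl methyl group.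

**6 ⇒ 5 + 4.** The O–CH2 bond of the allyl ether is cut. In 5 the hydroxyl para to the acetyl group is the only one not hydrogen-bonded to the carbonyl and is the most acidic, so a Mitsunobu reaction should alkylate it selectively and without C-allylation. Either SN2 or SN2' attack on the 2-substituted allyl unit gives the same ether.

**4 ⇒ 1 + 2 (through 3).** The bond between the homoprenyl chain and the central alkene carbon is cut. One copper-catalysed carbomagnesiation makes the whole 2-substituted allyl alcohol. It must place the alkyl group on the internal alkyne carbon.

## Other disconnections considered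

**Alternative 1:** The cut is pyranone C3–C4, with O1–C2 kept as the acyl–oxygen bond of an enol ester.
- **Forward step:** ethyl (2Z)-2-methyl-3-[[3-(2,4,6-trimethoxyphenyl)propanoyl]oxy]pent-2-enoate A1 would be deprotonated next to the acyl carbonyl. The enolate would attack the neighbouring ethyl ester (intramolecular Claisen, six-membered closure) to give 6-ethyl-4-hydroxy-5-methyl-3-[(2,4,6-trimethoxyphenyl)methyl]-2H-pyran-2-one A2.
- **In favour:** the bridge carbon is in the chain from the start, so self-coupling of two pyranone units cannot occur and ring C regiochemistry is fixed by connectivity. On this point it is better than the chosen plan.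
- **Against:** the enolate of an enol ester can fragment to a ketene and a β-keto ester enolate, or transfer the acyl group to carbon before closing. A2 has three methyl ethers, no acetyl group and no ring B. Cleaving three aryl methyl ethers needs Lewis-acid conditions that the diene and the O1–C2 bond would not survive, so the side chain and stereocentre would have to be added afterwards to a polyphenol.
- **Comparison:** on structure, it solves ring C and the bridge and leaves ring B and C2 open; the chosen plan does the reverse and leaves the bridge to an established last-step coupling. On mechanism, the Claisen closure is ordinary enolate chemistry and more predictable than the carbene insertion. On step economy, it is no shorter once acylation, demethylation and ring B are counted, and the stereocentre would be set later on more valuable material.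

**Alternative 2:** The cut removes C3a–C3 and O1–C2 and returns 1-[4-hydroxy-3-iodo-2,6-bis(methoxymethoxy)phenyl]ethanone A3 and β-myrcene A4.
- **Forward step:** zerovalent palladium with a chiral ligand would insert into the C–I bond. The aryl group would add to the CH2 terminus of the monosubstituted alkene of A4, and the phenoxide would attack the internal carbon of the π-allyl to give 1-[(2R)-4,6-bis(methoxymethoxy)-2-(6-methylhepta-1,5-dien-2-yl)-2,3-dihydro-1-benzofuran-5-yl]ethanone A5.
- **In favour:** two bonds and the stereocentre form in one step from a cheap terpene. The reaction belongs to a known class of enantioselective diene heteroannulations of 2-halophenols. No diazo compound and no separate side-chain synthesis are needed. On precedent and on bonds formed per step it is better than the chosen plan.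
- **Against:** A3 needs the hydroxyl para to the acetyl group free while the two chelated hydroxyls are protected, which is the reverse of their natural reactivity and costs several protecting-group steps. The iodide is flanked by two ortho oxygens. Regiocontrol must hold both between the two alkene termini of A4 and between the two ends of the π-allyl. The acetal groups of A5 are removed with acid, which the trisubstituted alkene and the O1–C2 bond tolerate poorly.
- **Comparison:** on structure, both plans reach the same ring B and use the same end game. On mechanism, this route rests on understood allylic substitution and the chosen plan on an untested carbene class. On step economy the two are about equal, since the side-chain step saved is offset by protection steps. Because it is known chemistry, a silyl-protected version is kept as the fallback for the key step.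

**Alternative 3:** The cut is pyranone C4–C5 and O1–C2.
- **Forward step:** silyl enol ether 15 of the chosen route would be C-acylated by 2-[(3-acetyl-2,4,6-trimethoxyphenyl)methyl]propanedioyl dichloride A6. The enol oxygen would then close the ring to give 3-[(3-acetyl-2,4,6-trimethoxyphenyl)methyl]-6-ethyl-4-hydroxy-5-methyl-2H-pyran-2-one A7.
- **In favour:** this is the same annulation as step 9 of the chosen route, so on that step the two are equal. The bridge and the acetyl group are already in place, which excludes pyranone self-coupling; on that point it is better.
- **Against:** A6 is a monosubstituted malonyl dichloride carrying an enolisable aryl ketone, so ketene formation and self-acylation threaten its preparation and use. In A7 the only free ring position is the future C3a. Ring B would then need selective cleavage of the one methyl ether para to the acetyl group, C–C bond formation between two oxygen substituents, an asymmetric closure, and removal of the last two methyl ethers in the presence of the diene.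
- **Comparison:** on structure, it fixes the achiral half early and postpones the hard part. On mechanism, its key step is as reliable as step 9. On step economy it is clearly longer, and the deprotection problem has no mild answer.

Key step: step 6

Assumption: the sense of induction of Rh2(PTAD)4 (dirhodium tetrakis[(1-adamantyl)(phthalimido)acetate]) on this carbene class cannot be predicted with confidence; the catalyst enantiomer in step 6 is the one that favours the configuration drawn.

## Route

Step 1
Reactants: 1 5-bromo-2-methylpent-2-ene; 2 prop-2-yn-1-ol
Product: 4 6-methyl-2-methylidenehept-5-en-1-ol, via Grignard reagent 3 (not isolated)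
Conditions: Mg, THF, 25–40 °C; then 2 (0.4 equiv), CuI (10 mol%), THF, −10 °C → rt; H2O
Reagents that add atoms: none
Why: Copper-catalysed carbomagnesiation of propargyl alcohol: the magnesium alkoxide directs anti addition of the alkyl group of 3 to the internal alkyne carbon through a five-membered chelate, and protonolysis of the vinylmagnesium species gives the 2-substituted allyl alcohol; one equivalent of 3 is consumed by the hydroxyl proton, so 3 is used in excess.

Step 2
Reactants: 5 2,4,6-trihydroxyacetophenone; 4 6-methyl-2-methylidenehept-5-en-1-ol
Product: 6 1-[2,6-dihydroxy-4-[(6-methyl-2-methylidenehept-5-en-1-yl)oxy]phenyl]ethanone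
Conditions: PPh3, DIAD, THF, 0 °C → rt (5 in slight excess)
Reagents that add atoms: none
Why: Mitsunobu etherification: the 4-hydroxyl of 5 is the only one not hydrogen-bonded to the acetyl group and is the most acidic, so it should be the one alkylated; the neutral conditions avoid the C-allylation that phloroglucinol anions show with allylic halides, and SN2 and SN2' attack on the 2-substituted allyl unit give the same ether.

Step 3
Reactants: 6 1-[2,6-dihydroxy-4-[(6-methyl-2-methylidenehept-5-en-1-yl)oxy]phenyl]ethanone
Product: 8 3-acetyl-2,4-dihydroxy-6-[(6-methyl-2-methylidenehept-5-en-1-yl)oxy]benzaldehyde, via iminium chloride 7 (not isolated)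
Conditions: (chloromethylidene)dimethylammonium chloride (1.2 equiv), MeCN/DMF, −10 → 0 °C; then H2O, NaOAc, 0 °C → rt
Reagents that add atoms: (chloromethylidene)dimethylammonium chloride (Vilsmeier reagent), ClC=[N+](C)C.[Cl-]; water, O
Why: Vilsmeier–Haack formylation: the two free ring positions of 6 are related by a mirror plane, so only one product is possible; the ring carries three oxygen donors and should react at or below 0 °C, which keeps the reagent away from the acetyl methyl group and the isolated alkenes, and the first formyl group deactivates the ring towards a second; buffered hydrolysis of 7 releases the aldehyde.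

Step 4
Reactants: 8 3-acetyl-2,4-dihydroxy-6-[(6-methyl-2-methylidenehept-5-en-1-yl)oxy]benzaldehyde
Product: 9 3-acetyl-2,4-bis[[tert-butyl(dimethyl)silyl]oxy]-6-[(6-methyl-2-methylidenehept-5-en-1-yl)oxy]benzaldehyde
Conditions: TBSOTf (2.5 equiv), 2,6-lutidine, CH2Cl2, −40 → 0 °C
Reagents that add atoms: tert-butyldimethylsilyl trifluoromethanesulfonate (TBSOTf), CC(C)(C)[Si](C)(C)OS(=O)(=O)C(F)(F)F
Why: Silylation of two chelated phenols needs the reactive triflate with a hindered pyridine base; the silyl ethers mask the acidic hydroxyls that would protonate the diazo compound in step 6 and offer the carbene no C–H bond next to oxygen.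

Step 5
Reactants: 9 3-acetyl-2,4-bis[[tert-butyl(dimethyl)silyl]oxy]-6-[(6-methyl-2-methylidenehept-5-en-1-yl)oxy]benzaldehyde
Product: 10 1-[2,6-bis[[tert-butyl(dimethyl)silyl]oxy]-3-[(E)-hydrazinylidenemethyl]-4-[(6-methyl-2-methylidenehept-5-en-1-yl)oxy]phenyl]ethanone
Conditions: N2H4 (1 M in THF, 5 equiv), 4 Å molecular sieves, THF, 0 °C, short reaction time
Reagents that add atoms: hydrazine, NN
Why: Hydrazone condensation at the aldehyde only, because the acetyl carbonyl sits between two silyloxy groups and is much less accessible; excess anhydrous hydrazine at 0 °C disfavours azine formation and limits attack at silicon, and the E isomer is expected with NH2 turned away from the ring.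

Step 6
Reactants: 10 1-[2,6-bis[[tert-butyl(dimethyl)silyl]oxy]-3-[(E)-hydrazinylidenemethyl]-4-[(6-methyl-2-methylidenehept-5-en-1-yl)oxy]phenyl]ethanone
Product: 12 1-[(2R)-4,6-bis[[tert-butyl(dimethyl)silyl]oxy]-2-(6-methylhepta-1,5-dien-2-yl)-2,3-dihydro-1-benzofuran-5-yl]ethanone, via diazo compound 11 (not isolated)
Conditions: MnO2 (10 equiv), CH2Cl2, 0 °C, cold filtration; filtrate added slowly to Rh2(PTAD)4 (1 mol%, enantiomer giving the (2R) product), CH2Cl2, −20 → 0 °C
Reagents that add atoms: none
Why: Proposed new method: MnO2 dehydrogenates hydrazone 10 to the aryldiazomethane 11, which the divalent rhodium carboxylate dimer Rh2(PTAD)4 converts with loss of N2 into a rhodium carbene carrying the aryl group and a hydrogen; the electrophilic carbene carbon then takes one hydrogen of the neighbouring O–CH2 group through a three-centre, hydride-transfer-like transition state and bonds to that carbon, forming C2–C3. The closest known reaction type is the dirhodium-catalysed enantioselective intramolecular C–H insertion of diaryl and aryl alkyl carbenes, made the same way from hydrazones, into ether α-C–H bonds to give 2,3-dihydrobenzofurans; the new element is a carbene with hydrogen in place of the second carbon substituent, which is less shielded and more prone to bimolecular coupling. Ring B is closed by 1,5-insertion through a five-membered transition state made up of the carbene carbon, C3a, C7a, O1 and C2. The C2 stereocentre is under catalyst control alone: the chiral carboxylate pocket decides which of the two enantiotopic O–CH2 hydrogens is taken, and insertion with retention at carbon turns that choice into the configuration. The step needs insertion to win over cyclopropanation of the adjacent 1,1-disubstituted alkene, over bimolecular coupling to azine or stilbene, and over intramolecular dipolar cycloaddition of 11 onto that alkene. The substrate helps in four ways: the C–H bond is activated twice (ether oxygen and alkene), the diazo carbon is flanked by two ortho substituents that slow bimolecular reactions, the silyl ethers offer no rival C–H bond next to oxygen, and 11 is made cold and fed slowly to the catalyst so that carbene formation outruns cycloaddition.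

Step 7
Reactants: 12 1-[(2R)-4,6-bis[[tert-butyl(dimethyl)silyl]oxy]-2-(6-methylhepta-1,5-dien-2-yl)-2,3-dihydro-1-benzofuran-5-yl]ethanone
Product: 13 1-[(2R)-4,6-dihydroxy-2-(6-methylhepta-1,5-dien-2-yl)-2,3-dihydro-1-benzofuran-5-yl]ethanone
Conditions: TBAF (2.2 equiv), AcOH (2.2 equiv), THF, 0 °C
Reagents that add atoms: none
Why: Fluoride cleavage of aryl silyl ethers, buffered with acetic acid so the phenoxides are protonated at once; the alkenes and the allylic ether at C2 are not touched and the stereocentre is not involved.

Step 8
Reactants: 14 pentan-3-one
Product: 15 trimethyl(pent-2-en-3-yloxy)silane (E/Z mixture)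
Conditions: TMSOTf, Et3N, Et2O, 0 °C
Reagents that add atoms: trimethylsilyl trifluoromethanesulfonate (TMSOTf), C[Si](C)(C)OS(=O)(=O)C(F)(F)F
Why: Silyl enol ether formation with a silyl triflate and an amine base; the ketone is symmetrical, so there is no regiochemical question, and both alkene isomers converge on the same pyranone in step 9.

Step 9
Reactants: 15 trimethyl(pent-2-en-3-yloxy)silane; 16 propanedioyl dichloride (malonyl dichloride)
Product: 17 6-ethyl-4-hydroxy-5-methyl-2H-pyran-2-one
Conditions: Et2O, −78 °C → rt
Reagents that add atoms: none
Why: Pyranone annulation of a silyl enol ether with malonyl dichloride (Effenberger type): C-acylation forms C4–C5 with loss of chlorotrimethylsilane, then the enol oxygen of the β-diketo acid chloride closes O1–C2 with loss of HCl, and the product is expected as the 4-hydroxy tautomer.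

Step 10
Reactants: 17 6-ethyl-4-hydroxy-5-methyl-2H-pyran-2-one
Product: 18 3-[(dimethylamino)methyl]-6-ethyl-4-hydroxy-5-methyl-2H-pyran-2-one
Conditions: dimethyl(methylidene)ammonium iodide (1.05 equiv), CH2Cl2, rt; then NaHCO3 (1 equiv), MeOH; isolated as the inner salt
Reagents that add atoms: dimethyl(methylidene)ammonium iodide (Eschenmoser's salt), C=[N+](C)C.[I-]
Why: Mannich reaction: C3 of the 4-hydroxypyranone is the nucleophilic carbon of a vinylogous acid and adds to the preformed iminium ion; only one aminomethyl group can enter because C3 is the only enolic CH.

Step 11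
Reactants: 13 1-[(2R)-4,6-dihydroxy-2-(6-methylhepta-1,5-dien-2-yl)-2,3-dihydro-1-benzofuran-5-yl]ethanone; 18 3-[(dimethylamino)methyl]-6-ethyl-4-hydroxy-5-methyl-2H-pyran-2-one
Product: 20 3-[[(2R)-5-acetyl-4,6-dihydroxy-2-(6-methylhepta-1,5-dien-2-yl)-2,3-dihydro-1-benzofuran-7-yl]methyl]-6-ethyl-4-hydroxy-5-methyl-2H-pyran-2-one, via methylidenepyrandione 19 (not isolated)
Conditions: 18 (1.2 equiv), MeCN, 60 °C, argon; pH 4 buffer on work-up
Reagents that add atoms: none
Why: Elimination–addition with the Mannich base as a latent Michael acceptor: on warming, 18 loses dimethylamine to give the 3-methylidene dione 19, and C7 of 13, the only free position of ring A and activated by O1 and the 6-hydroxyl, adds in a conjugate Friedel–Crafts sense; rearomatisation and enolisation give 20, and C2 is untouched under these near-neutral conditions.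

## Compound list

1 | 5-bromo-2-methylpent-2-ene | CC(C)=CCCBr | starting material
2 | prop-2-yn-1-ol | C#CCO | starting material
3 | (4-methylpent-3-en-1-yl)magnesium bromide | CC(C)=CCC[Mg]Br | intermediate (not isolated)
4 | 6-methyl-2-methylidenehept-5-en-1-ol | C=C(CO)CCC=C(C)C | intermediate
5 | 2,4,6-trihydroxyacetophenone | CC(=O)c1c(O)cc(O)cc1O | starting material
6 | 1-[2,6-dihydroxy-4-[(6-methyl-2-methylidenehept-5-en-1-yl)oxy]phenyl]ethanone | C=C(CCC=C(C)C)COc1cc(O)c(C(C)=O)c(O)c1 | intermediate
7 | N-[[3-acetyl-2,4-dihydroxy-6-[(6-methyl-2-methylidenehept-5-en-1-yl)oxy]phenyl]methylidene]-N-methylmethanaminium chloride | C=C(CCC=C(C)C)COc1cc(O)c(C(C)=O)c(O)c1C=[N+](C)C.[Cl-] | intermediate (not isolated)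
8 | 3-acetyl-2,4-dihydroxy-6-[(6-methyl-2-methylidenehept-5-en-1-yl)oxy]benzaldehyde | C=C(CCC=C(C)C)COc1cc(O)c(C(C)=O)c(O)c1C=O | intermediate
9 | 3-acetyl-2,4-bis[[tert-butyl(dimethyl)silyl]oxy]-6-[(6-methyl-2-methylidenehept-5-en-1-yl)oxy]benzaldehyde | C=C(CCC=C(C)C)COc1cc(O[Si](C)(C)C(C)(C)C)c(C(C)=O)c(O[Si](C)(C)C(C)(C)C)c1C=O | intermediate
10 | 1-[2,6-bis[[tert-butyl(dimethyl)silyl]oxy]-3-[(E)-hydrazinylidenemethyl]-4-[(6-methyl-2-methylidenehept-5-en-1-yl)oxy]phenyl]ethanone | C=C(CCC=C(C)C)COc1cc(O[Si](C)(C)C(C)(C)C)c(C(C)=O)c(O[Si](C)(C)C(C)(C)C)c1/C=N/N | intermediate (key-step precursor)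
11 | 1-[2,6-bis[[tert-butyl(dimethyl)silyl]oxy]-3-(diazomethyl)-4-[(6-methyl-2-methylidenehept-5-en-1-yl)oxy]phenyl]ethanone | C=C(CCC=C(C)C)COc1cc(O[Si](C)(C)C(C)(C)C)c(C(C)=O)c(O[Si](C)(C)C(C)(C)C)c1C=[N+]=[N-] | intermediate (not isolated)
12 | 1-[(2R)-4,6-bis[[tert-butyl(dimethyl)silyl]oxy]-2-(6-methylhepta-1,5-dien-2-yl)-2,3-dihydro-1-benzofuran-5-yl]ethanone | C=C(CCC=C(C)C)[C@H]1Cc2c(O[Si](C)(C)C(C)(C)C)c(C(C)=O)c(O[Si](C)(C)C(C)(C)C)cc2O1 | intermediate (key-step product)
13 | 1-[(2R)-4,6-dihydroxy-2-(6-methylhepta-1,5-dien-2-yl)-2,3-dihydro-1-benzofuran-5-yl]ethanone | C=C(CCC=C(C)C)[C@H]1Cc2c(O)c(C(C)=O)c(O)cc2O1 | intermediate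
14 | pentan-3-one | CCC(=O)CC | starting material
15 | trimethyl(pent-2-en-3-yloxy)silane (E/Z mixture) | CCC(=CC)O[Si](C)(C)C | intermediate
16 | propanedioyl dichloride | O=C(Cl)CC(=O)Cl | starting material
17 | 6-ethyl-4-hydroxy-5-methyl-2H-pyran-2-one | CCc1oc(=O)cc(O)c1C | intermediate
18 | 3-[(dimethylamino)methyl]-6-ethyl-4-hydroxy-5-methyl-2H-pyran-2-one | CCc1oc(=O)c(CN(C)C)c(O)c1C | intermediate
19 | 6-ethyl-5-methyl-3-methylidene-2H-pyran-2,4(3H)-dione | CCC1=C(C)C(=O)C(=C)C(=O)O1 | intermediate (not isolated)
20 | 3-[[(2R)-5-acetyl-4,6-dihydroxy-2-(6-methylhepta-1,5-dien-2-yl)-2,3-dihydro-1-benzofuran-7-yl]methyl]-6-ethyl-4-hydroxy-5-methyl-2H-pyran-2-one (CNP0294086.1) | C=C(CCC=C(C)C)[C@H]1Cc2c(O)c(C(C)=O)c(O)c(Cc3c(O)c(C)c(CC)oc3=O)c2O1 | target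

## Step count and least certain steps

Total: 11 steps. Longest linear sequence: 8 steps (1, 2, 3, 4, 5, 6, 7, 11); steps 8–10 form the three-step pyranone branch.

**Step 6 (key step, new method).**
- **Risk:** the unshielded aryl carbene may couple bimolecularly with remaining diazo compound. The diazo group may cyclise onto the tethered alkene by dipolar cycloaddition before it reaches the catalyst. The carbene may cyclopropanate that alkene. The catalyst may distinguish the two enantiotopic hydrogens poorly, because the carbene carries only a hydrogen where known substrates carry a second carbon group.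
- **Fallback (known chemistry):** set out from 5 and return at 12.
  - Mitsunobu benzylation of the 4-hydroxyl (BnOH, PPh3, DIAD) would give 1-[4-(benzyloxy)-2,6-dihydroxyphenyl]ethanone F1.
  - Silylation (TBSOTf, 2,6-lutidine) would give 1-[4-(benzyloxy)-2,6-bis[[tert-butyl(dimethyl)silyl]oxy]phenyl]ethanone F2.
  - Hydrogenolysis (H2, Pd/C, EtOAc) would give 1-[2,6-bis[[tert-butyl(dimethyl)silyl]oxy]-4-hydroxyphenyl]ethanone F3.
  - Iodination ortho to the free hydroxyl (N-iodosuccinimide, CH2Cl2, 0 °C; the two ortho positions are equivalent) would give 1-[2,6-bis[[tert-butyl(dimethyl)silyl]oxy]-4-hydroxy-3-iodophenyl]ethanone F4.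
  - Enantioselective heteroannulation of F4 with β-myrcene A4 (Pd2(dba)3 as the zerovalent palladium source, a chiral monophosphine, K2CO3, about 80 °C) should give 12. This is Heck-type arylation of the monosubstituted alkene followed by phenoxide attack on the π-allyl.

**Step 5.**
- **Risk:** hydrazine may remove silyl groups by attack at silicon, since aryl silyl ethers ortho to a carbonyl are activated. It may also condense at the ketone, or the product may disproportionate to the azine on standing.
- **Fallback:** set out from 9 and return at 11. Condensation with 1,2-bis(tert-butyldimethylsilyl)hydrazine and catalytic Sc(OTf)3 under anhydrous, non-nucleophilic conditions would give 1-[2,6-bis[[tert-butyl(dimethyl)silyl]oxy]-3-[(E)-[[tert-butyl(dimethyl)silyl]hydrazinylidene]methyl]-4-[(6-methyl-2-methylidenehept-5-en-1-yl)oxy]phenyl]ethanone F5. Oxidation of F5 with (difluoroiodo)benzene and 2-chloropyridine in CH2Cl2 at low temperature should give 11 directly, which is passed to the rhodium catalyst as in step 6.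

**Step 3.**
- **Risk:** HCl released during substitution may add to or cyclise the diene. The reagent may attack the acetyl methyl group, leading to chromone-type ring closure with the neighbouring hydroxyl.
- **Fallback:** set out from 5 and return at 8 by reversing the order. Vilsmeier formylation of 5, which has no sensitive group, would give 3-acetyl-2,4,6-trihydroxybenzaldehyde F6. Mitsunobu etherification of F6 with 4 should then alkylate the hydroxyl para to the acetyl group. That hydroxyl is expected to be the only one not hydrogen-bonded when the middle hydroxyl binds the formyl oxygen and the remaining hydroxyl binds the acetyl oxygen. The price is a regiochemical question that the main route avoids by symmetry.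

**Step 11.**
- **Risk:** the aminomethyl group may transfer between pyranone units, leading to pyranone self-coupling. Addition may occur through a phenol oxygen, or the methylidene dione may undergo hetero-Diels–Alder reaction with the side-chain alkenes.
- **Fallback:** set out from 13 and return at 20 with the roles of the partners reversed. Aminomethylation of 13 at C7 with dimethyl(methylidene)ammonium iodide would give 1-[(2R)-7-[(dimethylamino)methyl]-4,6-dihydroxy-2-(6-methylhepta-1,5-dien-2-yl)-2,3-dihydro-1-benzofuran-5-yl]ethanone F7. Heating F7 with 17 in MeCN should expel dimethylamine and let C3 of 17 add to the resulting ortho-quinone methide, so that no electrophilic pyranone species is ever present.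

**Step 1.**
- **Risk:** carbometalation with a primary alkyl Grignard reagent may be sluggish, with loss of 3 to protonation and Wurtz coupling.
- **Fallback:** set out from 1 and return at 4.
  - Alkylation of triethyl phosphonoacetate with 1 (NaH, DMF) would give ethyl 2-(diethoxyphosphoryl)-6-methylhept-5-enoate F8.
  - Horner–Wadsworth–Emmons reaction with aqueous formaldehyde and K2CO3 would give ethyl 6-methyl-2-methylidenehept-5-enoate F9.
  - Reduction with DIBAL-H (CH2Cl2, −78 °C) would give 4.

## Further compounds

F1 | step 6 | 1-[4-(benzyloxy)-2,6-dihydroxyphenyl]ethanone | CC(=O)c1c(O)cc(OCc2ccccc2)cc1O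
F2 | step 6 | 1-[4-(benzyloxy)-2,6-bis[[tert-butyl(dimethyl)silyl]oxy]phenyl]ethanone | CC(=O)c1c(O[Si](C)(C)C(C)(C)C)cc(OCc2ccccc2)cc1O[Si](C)(C)C(C)(C)C
F3 | step 6 | 1-[2,6-bis[[tert-butyl(dimethyl)silyl]oxy]-4-hydroxyphenyl]ethanone | CC(=O)c1c(O[Si](C)(C)C(C)(C)C)cc(O)cc1O[Si](C)(C)C(C)(C)C
F4 | step 6 | 1-[2,6-bis[[tert-butyl(dimethyl)silyl]oxy]-4-hydroxy-3-iodophenyl]ethanone | CC(=O)c1c(O[Si](C)(C)C(C)(C)C)cc(O)c(I)c1O[Si](C)(C)C(C)(C)C
F5 | step 5 | 1-[2,6-bis[[tert-butyl(dimethyl)silyl]oxy]-3-[(E)-[[tert-butyl(dimethyl)silyl]hydrazinylidene]methyl]-4-[(6-methyl-2-methylidenehept-5-en-1-yl)oxy]phenyl]ethanone | C=C(CCC=C(C)C)COc1cc(O[Si](C)(C)C(C)(C)C)c(C(C)=O)c(O[Si](C)(C)C(C)(C)C)c1/C=N/N[Si](C)(C)C(C)(C)C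
F6 | step 3 | 3-acetyl-2,4,6-trihydroxybenzaldehyde | CC(=O)c1c(O)cc(O)c(C=O)c1O
F7 | step 11 | 1-[(2R)-7-[(dimethylamino)methyl]-4,6-dihydroxy-2-(6-methylhepta-1,5-dien-2-yl)-2,3-dihydro-1-benzofuran-5-yl]ethanone | C=C(CCC=C(C)C)[C@H]1Cc2c(O)c(C(C)=O)c(O)c(CN(C)C)c2O1
F8 | step 1 | ethyl 2-(diethoxyphosphoryl)-6-methylhept-5-enoate | CCOC(=O)C(CCC=C(C)C)P(=O)(OCC)OCC
F9 | step 1 | ethyl 6-methyl-2-methylidenehept-5-enoate | C=C(CCC=C(C)C)C(=O)OCC
A1 | alternative 1 | ethyl (2Z)-2-methyl-3-[[3-(2,4,6-trimethoxyphenyl)propanoyl]oxy]pent-2-enoate | CCOC(=O)/C(C)=C(/CC)OC(=O)CCc1c(OC)cc(OC)cc1OC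
A2 | alternative 1 | 6-ethyl-4-hydroxy-5-methyl-3-[(2,4,6-trimethoxyphenyl)methyl]-2H-pyran-2-one | CCc1oc(=O)c(Cc2c(OC)cc(OC)cc2OC)c(O)c1C
A3 | alternative 2 | 1-[4-hydroxy-3-iodo-2,6-bis(methoxymethoxy)phenyl]ethanone | CC(=O)c1c(OCOC)cc(O)c(I)c1OCOC
A4 | alternative 2 | β-myrcene (7-methyl-3-methylideneocta-1,6-diene) | C=CC(=C)CCC=C(C)C
A5 | alternative 2 | 1-[(2R)-4,6-bis(methoxymethoxy)-2-(6-methylhepta-1,5-dien-2-yl)-2,3-dihydro-1-benzofuran-5-yl]ethanone | C=C(CCC=C(C)C)[C@H]1Cc2c(OCOC)c(C(C)=O)c(OCOC)cc2O1
A6 | alternative 3 | 2-[(3-acetyl-2,4,6-trimethoxyphenyl)methyl]propanedioyl dichloride | CC(=O)c1c(OC)cc(OC)c(CC(C(=O)Cl)C(=O)Cl)c1OC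
A7 | alternative 3 | 3-[(3-acetyl-2,4,6-trimethoxyphenyl)methyl]-6-ethyl-4-hydroxy-5-methyl-2H-pyran-2-one | CCc1oc(=O)c(Cc2c(OC)cc(OC)c(C(C)=O)c2OC)c(O)c1C
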